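**Retrosynthetic overview**

1. Numbering: left decalin C1–C10 (C3 carbinol, C4 CMe2, C5-H and C10-Me at the A/B fusion, diene C6=C7–C8=C9). Linker C11–C1′. Right half C2′–C11′ numbered along its acyclic precursor (ring C = cyclohexane C2′–C7′, ring D = oxepanone O/C6′–C11′).
2. The last C–C bond is C9–C11, made by B-alkyl Suzuki–Miyaura coupling of dienyl triflate 15 (rings A/B) with the borane from vinyl compound 29 (rings C/D). Oxidation of the C10′ alcohol to the ketone and desilylation at C3 follow.
3. Triflate 15 comes from the trans-decalin enedione 11. Ring B is an aldol condensation C8→C7. Ring A is the one-carbon enlargement of the cyclopentane C1–C2–C3–C5–C10 of carbinol 8, by insertion of C4 (CMe2) between C3 and C5.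
4. Enabling feature: in ring A the oxygenated C3 is flanked by the quaternary C4 (two methyl groups), which is bonded to the tertiary ring-fusion carbon C5. The unit C3(=O)–C4Me2–C5 is the retron of a semipinacol shift of C5 from C3 to a Me2C cation centre.
5. Carbinol 8 comes from 3-methylcyclopentenone by asymmetric conjugate addition and allylation (sets C10 and C5). Compound 29 comes from geranyl bromide and methyl acetoacetate via Shi diepoxide 23. Ring order: cyclopentane (bought) → A → B (both in step 5); D and C together (step 13).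

Key step: step 5

Assumption: the sense of induction of the chiral ligand (step 1) and of the D-fructose-derived ketone (step 12) is taken from the closest known substrate classes; if it is opposite, the enantiomeric ligand or ketone is used.

**Rings A and B (steps 1–8)**

Step 1
Reactants: 1 3-methylcyclopent-2-en-1-one
Product: 3 (R)-{[3-(but-1-en-2-yl)-3-methylcyclopent-1-en-1-yl]oxy}trimethylsilane, via aluminium enolate 2 (not isolated)
Conditions: 2-bromobut-1-ene, t-BuLi (2 equiv), Et2O, −78 °C; Me2AlCl, −78 °C to rt; then 1, Cu(O2CC4H3S) (copper thiophene-2-carboxylate, monovalent copper, 10 mol %), chiral P,P-diphenyl-N,N-bis(1-arylethyl)phosphinous amide ligand (11 mol %), Et2O, −10 °C; then Me3SiOTf, −78 to 0 °C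
Reagents that add atoms: 2-bromobut-1-ene CCC(Br)=C; trimethylsilyl triflate C[Si](C)(C)OS(=O)(=O)C(F)(F)F
Why: Copper-catalysed asymmetric conjugate addition of an alkenylalane to a β-substituted cyclic enone, in which the chiral copper complex selects the enone face and so sets the quaternary C10, while silylation fixes the enolate regiochemistry between C3 and C5.

Step 2
Reactants: 3 (R)-{[3-(but-1-en-2-yl)-3-methylcyclopent-1-en-1-yl]oxy}trimethylsilane
Product: 5 (2S,3R)-2-allyl-3-(but-1-en-2-yl)-3-methylcyclopentan-1-one, via lithium enolate 4 (not isolated)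
Conditions: MeLi, THF, 0 °C; then allyl iodide, DMPU, −78 to −20 °C
Reagents that add atoms: allyl iodide C=CCI
Why: Regiospecific enolate alkylation in which the lithium enolate released from the silyl enol ether is allylated anti to the larger butenyl group on the neighbouring C10, which sets C5 trans to the C9 substituent (also the thermodynamic isomer).

Step 3
Reactants: 5 (2S,3R)-2-allyl-3-(but-1-en-2-yl)-3-methylcyclopentan-1-one
Product: 7 (2S,3R)-2-(2,2-dimethoxyethyl)-3-methyl-3-propanoylcyclopentan-1-one, via keto aldehyde 6 (not isolated)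
Conditions: O3, CH2Cl2/MeOH, −78 °C; Me2S; then HC(OMe)3, PPTS, MeOH, 0 °C
Reagents that add atoms: ozone [O-][O+]=O; trimethyl orthoformate COC(OC)OC
Why: Ozonolysis with reductive work-up turns both terminal alkenes into the C9 propanoyl ketone and the C7 aldehyde, and mild chemoselective acetalisation masks only the aldehyde without any base that could epimerise C5.

Step 4
Reactants: 7 (2S,3R)-2-(2,2-dimethoxyethyl)-3-methyl-3-propanoylcyclopentan-1-one
Product: 8 1-[(1R,2S)-2-(2,2-dimethoxyethyl)-3-hydroxy-1-methyl-3-(prop-1-en-2-yl)cyclopentyl]propan-1-one (both epimers at the carbinol carbon)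
Conditions: CeCl3, isopropenylmagnesium bromide, THF, −78 °C
Reagents that add atoms: isopropenylmagnesium bromide CC(=C)[Mg]Br
Why: 1,2-Addition of a non-basic organocerium reagent, which prefers the ring ketone C3 over the C9 ketone next to the quaternary C10 and does not enolise C5; the new carbinol centre needs no control because step 5 erases it.

Step 5
Reactants: 8 1-[(1R,2S)-2-(2,2-dimethoxyethyl)-3-hydroxy-1-methyl-3-(prop-1-en-2-yl)cyclopentyl]propan-1-one
Product: 11 (4aR,8aR)-2,5,5,8a-tetramethyl-4a,5,8,8a-tetrahydronaphthalene-1,6(4H,7H)-dione, via ring-enlarged keto acetal 9 (not isolated), via keto aldehyde 10 (not isolated)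
Conditions: [N,N′-bis(3,5-di-tert-butylsalicylidene)-1,2-cyclohexanediaminato]cobalt, Co(C36H52N2O2) (divalent cobalt, 5 mol %), N-fluoro-2,4,6-trimethylpyridinium triflate, PhSiH3, PhCF3, 0 °C to rt; then 2 M HCl, THF, 45 °C
Reagents that add atoms: none
Why: A cobalt hydride formed from the cobalt complex, the N-fluoropyridinium salt and PhSiH3 transfers a hydrogen atom to the CH2 end of the only alkene; the tertiary C4 radical is carried through an alkylcobalt species (tetravalent cobalt) to cation level, and C5 shifts from C3 to C4 while the C3 hydroxyl becomes the C3 ketone, so the cyclopentane C1–C2–C3–C5–C10 takes up C4 and becomes ring A (9). The closest known reaction type is the hydrogen-atom-transfer-initiated radical–polar crossover semipinacol rearrangement of tertiary allylic alcohols, the neutral counterpart of the pinacol ring enlargement of 1-(2-hydroxypropan-2-yl)cyclopentanol to 2,2-dimethylcyclohexanone and the reverse of the acid-induced contraction of 3-hydroxy-4,4-dimethyl A rings. Ring A is enlarged by a 1,2-shift rather than closed, and ring B is then closed in the same flask, after acid hydrolysis of the acetal to 10, by a 6-(enolexo)-exo-trig aldol addition of the C8 enol to the C7 aldehyde followed by dehydration. No new stereocentre is made: C5 migrates with retention, C10 is untouched, their trans relation in 8 becomes the trans A/B fusion of 11, and both carbinol epimers of 8 converge on one ketone. The step needs migration of C5 rather than C2, which the higher substitution of C5 secures; it needs hydrogen-atom transfer at one site only, which the single C=C of 8 secures; and it needs one aldol mode, which follows because C9 can enolise only towards C8 and the competing C2→C7 aldol cannot dehydrate at a bridgehead and reverts. In one operation the step sets the ring A size, the quaternary C4 with both methyl groups, the C3 carbonyl, ring B and the C7=C8–C9=O enone.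

Step 6
Reactants: 11 (4aR,8aR)-2,5,5,8a-tetramethyl-4a,5,8,8a-tetrahydronaphthalene-1,6(4H,7H)-dione
Product: 12 (4aR,6R,8aR)-6-hydroxy-2,5,5,8a-tetramethyl-4a,5,6,7,8,8a-hexahydronaphthalen-1(4H)-one
Conditions: NaBH4, MeOH/CH2Cl2 (1:1), −78 to −40 °C
Reagents that add atoms: none
Why: Chemoselective borohydride reduction in which the saturated C3 ketone reacts before the conjugated C9 ketone flanked by C10 and C8-Me, and hydride arrives from the face opposite the axial C10 and C4 methyl groups to give the equatorial C3 alcohol.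

Step 7
Reactants: 12 (4aR,6R,8aR)-6-hydroxy-2,5,5,8a-tetramethyl-4a,5,6,7,8,8a-hexahydronaphthalen-1(4H)-one
Product: 13 (4aR,6R,8aR)-6-[(tert-butyldimethylsilyl)oxy]-2,5,5,8a-tetramethyl-4a,5,6,7,8,8a-hexahydronaphthalen-1(4H)-one
Conditions: TBSOTf, 2,6-lutidine, CH2Cl2, 0 °C
Reagents that add atoms: tert-butyldimethylsilyl triflate CC(C)(C)[Si](C)(C)OS(=O)(=O)C(F)(F)F
Why: Silyl ether protection with the reactive silyl triflate, which is needed for the hindered alcohol next to C4 and touches no stereocentre.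

Step 8
Reactants: 13 (4aR,6R,8aR)-6-[(tert-butyldimethylsilyl)oxy]-2,5,5,8a-tetramethyl-4a,5,6,7,8,8a-hexahydronaphthalen-1(4H)-one
Product: 15 (4aR,6R,8aR)-6-[(tert-butyldimethylsilyl)oxy]-2,5,5,8a-tetramethyl-4a,5,6,7,8,8a-hexahydronaphthalen-1-yl trifluoromethanesulfonate, via potassium dienolate 14 (not isolated)
Conditions: KHMDS, THF, −78 °C; then PhNTf2, −78 to 0 °C
Reagents that add atoms: N-phenylbis(trifluoromethanesulfonimide) O=S(=O)(N(c1ccccc1)S(=O)(=O)C(F)(F)F)C(F)(F)F
Why: Dienyl triflate formation in which the quaternary C10 leaves only the γ-hydrogen at C6 for deprotonation, so O-sulfonylation of the extended dienolate gives the C6=C7–C8=C9 diene with the leaving group on C9 and leaves C5 untouched.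

**Rings C and D (steps 9–17)**

Step 9
Reactants: 16 methyl acetoacetate; 17 geranyl bromide
Product: 19 methyl (6E)-7,11-dimethyl-3-oxododeca-6,10-dienoate, via acetoacetate dianion 18 (not isolated)
Conditions: NaH, THF, 0 °C; n-BuLi, 0 °C; then 17, 0 °C; aq. HCl
Reagents that add atoms: none
Why: γ-Alkylation of the acetoacetate dianion, whose more reactive terminal carbanion displaces the allylic bromide without touching the E alkene.

Step 10
Reactants: 19 methyl (6E)-7,11-dimethyl-3-oxododeca-6,10-dienoate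
Product: 21 methyl (2Z,6E)-3-[(diethoxyphosphoryl)oxy]-7,11-dimethyldodeca-2,6,10-trienoate, via sodium enolate 20 (not isolated)
Conditions: NaH, Et2O, 0 °C; then ClP(O)(OEt)2
Reagents that add atoms: diethyl chlorophosphate CCOP(=O)(Cl)OCC
Why: O-Phosphorylation of the chelated sodium enolate of a β-keto ester, whose chelate holds the enolate oxygen cis to the ester and so gives the Z enol phosphate.

Step 11
Reactants: 21 methyl (2Z,6E)-3-[(diethoxyphosphoryl)oxy]-7,11-dimethyldodeca-2,6,10-trienoate
Product: 22 methyl (2Z,6E)-7,11-dimethyl-3-[(trimethylsilyl)methyl]dodeca-2,6,10-trienoate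
Conditions: Me3SiCH2MgCl, Ni(acac)2 (5 mol %), THF, 0 °C to rt
Reagents that add atoms: (trimethylsilyl)methylmagnesium chloride C[Si](C)(C)C[Mg]Cl
Why: Nickel-catalysed Kumada-type cross-coupling of an enol phosphate, which proceeds with retention of alkene geometry and installs the allylsilane with C1′ trans to C4′ as the later chair cyclisation requires.

Step 12
Reactants: 22 methyl (2Z,6E)-7,11-dimethyl-3-[(trimethylsilyl)methyl]dodeca-2,6,10-trienoate
Product: 23 methyl (2Z)-5-{(2R,3R)-3-[2-((2R)-3,3-dimethyloxiran-2-yl)ethyl]-3-methyloxiran-2-yl}-3-[(trimethylsilyl)methyl]pent-2-enoate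
Conditions: 1,2:4,5-di-O-isopropylidene-β-D-erythro-2,3-hexodiulo-2,6-pyranose (0.6 equiv), KHSO5 (as Oxone), K2CO3, Bu4NHSO4, MeCN/CH2(OMe)2/aq. Na2B4O7 buffer, 0 °C
Reagents that add atoms: potassium peroxymonosulfate [K+].OOS(=O)(=O)[O-]
Why: Shi epoxidation in which the chiral dioxirane oxidises the two electron-rich trisubstituted alkenes and leaves the ester-conjugated C2′=C3′ alkene, with reagent control setting C6′ and C7′ (R,R) and C10′ (R).

Step 13
Reactants: 23 methyl (2Z)-5-{(2R,3R)-3-[2-((2R)-3,3-dimethyloxiran-2-yl)ethyl]-3-methyloxiran-2-yl}-3-[(trimethylsilyl)methyl]pent-2-enoate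
Product: 25 methyl (3R,5aR,6S,9aR)-3-hydroxy-2,2,5a-trimethyl-7-methylidenedecahydro-1-benzoxepine-6-carboxylate, via trimethylsilyl ether 24 (not isolated)
Conditions: Me3SiOTf, 2,6-di-tert-butyl-4-methylpyridine, CH2Cl2, −78 °C; then citric acid, MeOH, rt
Reagents that add atoms: none
Why: Epoxide-opening oxa-/carbacyclisation cascade in which the activated terminal epoxide is opened at its tertiary C11′ by the oxygen of the inner epoxide (ring D), and the resulting epoxonium ion is opened at C7′ with inversion by the allylsilane carbon C2′ through a chair (ring C); this keeps C6′, sets C7′ for the trans C/D fusion, puts the ester on C2′ equatorial and ends in the exocyclic alkene on loss of silicon.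

Step 14
Reactants: 25 methyl (3R,5aR,6S,9aR)-3-hydroxy-2,2,5a-trimethyl-7-methylidenedecahydro-1-benzoxepine-6-carboxylate
Product: 26 methyl (3R,5aR,6S,7S,9aR)-3-hydroxy-2,2,5a,7-tetramethyldecahydro-1-benzoxepine-6-carboxylate
Conditions: H2 (1 atm), PtO2, EtOAc, rt
Reagents that add atoms: none
Why: Heterogeneous catalytic hydrogenation in which the catalyst approaches the exocyclic alkene from the face opposite the axial C7′ methyl group, so hydrogen enters C3′ from that face and the new methyl group becomes axial, cis to the C7′ methyl and the C2′ substituent.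

Step 15
Reactants: 26 methyl (3R,5aR,6S,7S,9aR)-3-hydroxy-2,2,5a,7-tetramethyldecahydro-1-benzoxepine-6-carboxylate
Product: 27 (3R,5aR,6S,7S,9aR)-6-(hydroxymethyl)-2,2,5a,7-tetramethyldecahydro-1-benzoxepin-3-ol
Conditions: LiAlH4, THF, 0 °C to rt
Reagents that add atoms: none
Why: Hydride reduction of the ester to the primary alcohol, which touches no stereocentre.

Step 16
Reactants: 27 (3R,5aR,6S,7S,9aR)-6-(hydroxymethyl)-2,2,5a,7-tetramethyldecahydro-1-benzoxepin-3-ol
Product: 28 (3R,5aR,6S,7S,9aR)-3-hydroxy-2,2,5a,7-tetramethyldecahydro-1-benzoxepine-6-carbaldehyde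
Conditions: TEMPO (10 mol %), PhI(OAc)2, CH2Cl2, rt
Reagents that add atoms: none
Why: Oxoammonium (TEMPO) oxidation, which is selective for the primary alcohol over the hindered secondary C10′ alcohol and gives the equatorial and therefore configurationally stable aldehyde.

Step 17
Reactants: 28 (3R,5aR,6S,7S,9aR)-3-hydroxy-2,2,5a,7-tetramethyldecahydro-1-benzoxepine-6-carbaldehyde
Product: 29 (3R,5aR,6S,7S,9aR)-6-ethenyl-2,2,5a,7-tetramethyldecahydro-1-benzoxepin-3-ol
Conditions: Ph3PCH3Br, KHMDS (excess ylide), THF, −78 to 0 °C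
Reagents that add atoms: methyltriphenylphosphonium bromide C[P+](c1ccccc1)(c1ccccc1)c1ccccc1.[Br-]
Why: Wittig methylenation at low temperature, which converts the aldehyde into the vinyl group carrying both linker carbons, tolerates the free hydroxyl and does not epimerise C2′.

**Coupling and endgame (steps 18–20)**

Step 18
Reactants: 29 (3R,5aR,6S,7S,9aR)-6-ethenyl-2,2,5a,7-tetramethyldecahydro-1-benzoxepin-3-ol; 15 (4aR,6R,8aR)-6-[(tert-butyldimethylsilyl)oxy]-2,5,5,8a-tetramethyl-4a,5,6,7,8,8a-hexahydronaphthalen-1-yl trifluoromethanesulfonate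
Product: 31 coupled diene alcohol (target skeleton with C3 OTBS and (R)-C10′ OH), via alkylborane 30 (not isolated)
Conditions: 29, 9-BBN-H (2.5 equiv), THF, rt; then 15, Pd(dppf)Cl2 (10 mol %), AsPh3, Cs2CO3, DMF/H2O, 45 °C
Reagents that add atoms: none
Why: Anti-Markovnikov hydroboration of the vinyl group followed by B-alkyl Suzuki–Miyaura coupling with the dienyl triflate, which forms the C9–C11 bond with the diene already in place and changes no stereocentre.

Step 19
Reactants: 31 coupled diene alcohol (target skeleton with C3 OTBS and (R)-C10′ OH)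
Product: 32 C3 O-TBS ether of the target
Conditions: Dess–Martin periodinane, CH2Cl2, 0 °C to rt
Reagents that add atoms: none
Why: Dess–Martin oxidation of the only free alcohol to the oxepanone ketone under near-neutral conditions that leave the diene and the silyl ether intact.

Step 20
Reactants: 32 C3 O-TBS ether of the target
Product: 33 CNP0106412.2 (target)
Conditions: TBAF, THF, 45 °C
Reagents that add atoms: none
Why: Fluoride-mediated desilylation, which frees the C3 alcohol without acid that could isomerise the diene and without touching any stereocentre.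

**Compound list**

1 | 3-methylcyclopent-2-en-1-one | CC1=CC(=O)CC1 | starting material
2 | dimethylaluminium (R)-3-(but-1-en-2-yl)-3-methylcyclopent-1-en-1-olate | C[Al](C)OC1=C[C@](C)(C(=C)CC)CC1 | intermediate
3 | (R)-{[3-(but-1-en-2-yl)-3-methylcyclopent-1-en-1-yl]oxy}trimethylsilane | C[Si](C)(C)OC1=C[C@](C)(C(=C)CC)CC1 | intermediate
4 | lithium (R)-3-(but-1-en-2-yl)-3-methylcyclopent-1-en-1-olate | [Li]OC1=C[C@](C)(C(=C)CC)CC1 | intermediate
5 | (2S,3R)-2-allyl-3-(but-1-en-2-yl)-3-methylcyclopentan-1-one | O=C1[C@@H](CC=C)[C@](C)(C(=C)CC)CC1 | intermediate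
6 | (2S,3R)-3-methyl-2-(2-oxoethyl)-3-propanoylcyclopentan-1-one | O=C1[C@@H](CC=O)[C@](C)(C(=O)CC)CC1 | intermediate
7 | (2S,3R)-2-(2,2-dimethoxyethyl)-3-methyl-3-propanoylcyclopentan-1-one | O=C1[C@@H](CC(OC)OC)[C@](C)(C(=O)CC)CC1 | intermediate
8 | 1-[(1R,2S)-2-(2,2-dimethoxyethyl)-3-hydroxy-1-methyl-3-(prop-1-en-2-yl)cyclopentyl]propan-1-one, both carbinol epimers | OC1(C(C)=C)[C@@H](CC(OC)OC)[C@](C)(C(=O)CC)CC1 | intermediate
9 | (3R,4R)-3-(2,2-dimethoxyethyl)-2,2,4-trimethyl-4-propanoylcyclohexan-1-one | O=C1C(C)(C)[C@@H](CC(OC)OC)[C@](C)(C(=O)CC)CC1 | intermediate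
10 | (3R,4R)-2,2,4-trimethyl-3-(2-oxoethyl)-4-propanoylcyclohexan-1-one | O=C1C(C)(C)[C@@H](CC=O)[C@](C)(C(=O)CC)CC1 | intermediate
11 | (4aR,8aR)-2,5,5,8a-tetramethyl-4a,5,8,8a-tetrahydronaphthalene-1,6(4H,7H)-dione, trans-fused | O=C1CC[C@@]2(C)C(=O)C(C)=CC[C@@H]2C1(C)C | intermediate
12 | (4aR,6R,8aR)-6-hydroxy-2,5,5,8a-tetramethyl-4a,5,6,7,8,8a-hexahydronaphthalen-1(4H)-one | O[C@@H]1CC[C@@]2(C)C(=O)C(C)=CC[C@@H]2C1(C)C | intermediate
13 | (4aR,6R,8aR)-6-[(tert-butyldimethylsilyl)oxy]-2,5,5,8a-tetramethyl-4a,5,6,7,8,8a-hexahydronaphthalen-1(4H)-one | CC(C)(C)[Si](C)(C)O[C@@H]1CC[C@@]2(C)C(=O)C(C)=CC[C@@H]2C1(C)C | intermediate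
14 | potassium dienolate of 13 (O on C9, C9=C8–C7=C6) | CC(C)(C)[Si](C)(C)O[C@@H]1CC[C@@]2(C)C(O[K])=C(C)C=C[C@@H]2C1(C)C | intermediate
15 | (4aR,6R,8aR)-6-[(tert-butyldimethylsilyl)oxy]-2,5,5,8a-tetramethyl-4a,5,6,7,8,8a-hexahydronaphthalen-1-yl trifluoromethanesulfonate | CC(C)(C)[Si](C)(C)O[C@@H]1CC[C@@]2(C)C(OS(=O)(=O)C(F)(F)F)=C(C)C=C[C@@H]2C1(C)C | intermediate
16 | methyl acetoacetate | COC(=O)CC(C)=O | starting material
17 | geranyl bromide, (2E)-1-bromo-3,7-dimethylocta-2,6-diene | CC(C)=CCC/C(C)=C/CBr | starting material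
18 | sodium lithium dianion of methyl acetoacetate | [Li]CC(O[Na])=CC(=O)OC | intermediate
19 | methyl (6E)-7,11-dimethyl-3-oxododeca-6,10-dienoate | COC(=O)CC(=O)CC/C=C(\C)CCC=C(C)C | intermediate
20 | sodium (Z)-enolate of 19 | COC(=O)/C=C(\O[Na])CC/C=C(\C)CCC=C(C)C | intermediate
21 | methyl (2Z,6E)-3-[(diethoxyphosphoryl)oxy]-7,11-dimethyldodeca-2,6,10-trienoate | COC(=O)/C=C(\OP(=O)(OCC)OCC)CC/C=C(\C)CCC=C(C)C | intermediate
22 | methyl (2Z,6E)-7,11-dimethyl-3-[(trimethylsilyl)methyl]dodeca-2,6,10-trienoate | COC(=O)/C=C(\C[Si](C)(C)C)CC/C=C(\C)CCC=C(C)C | intermediate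
23 | (6′R,7′R,10′R)-diepoxide of 22 | COC(=O)/C=C(\C[Si](C)(C)C)CC[C@H]1O[C@]1(C)CC[C@H]1OC1(C)C | intermediate
24 | methyl (3R,5aR,6S,9aR)-2,2,5a-trimethyl-7-methylidene-3-[(trimethylsilyl)oxy]decahydro-1-benzoxepine-6-carboxylate | COC(=O)[C@H]1C(=C)CC[C@H]2OC(C)(C)[C@H](O[Si](C)(C)C)CC[C@@]21C | intermediate
25 | methyl (3R,5aR,6S,9aR)-3-hydroxy-2,2,5a-trimethyl-7-methylidenedecahydro-1-benzoxepine-6-carboxylate | COC(=O)[C@H]1C(=C)CC[C@H]2OC(C)(C)[C@H](O)CC[C@@]21C | intermediate
26 | methyl (3R,5aR,6S,7S,9aR)-3-hydroxy-2,2,5a,7-tetramethyldecahydro-1-benzoxepine-6-carboxylate | COC(=O)[C@H]1[C@@H](C)CC[C@H]2OC(C)(C)[C@H](O)CC[C@@]21C | intermediate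
27 | (3R,5aR,6S,7S,9aR)-6-(hydroxymethyl)-2,2,5a,7-tetramethyldecahydro-1-benzoxepin-3-ol | OC[C@H]1[C@@H](C)CC[C@H]2OC(C)(C)[C@H](O)CC[C@@]21C | intermediate
28 | (3R,5aR,6S,7S,9aR)-3-hydroxy-2,2,5a,7-tetramethyldecahydro-1-benzoxepine-6-carbaldehyde | O=C[C@H]1[C@@H](C)CC[C@H]2OC(C)(C)[C@H](O)CC[C@@]21C | intermediate
29 | (3R,5aR,6S,7S,9aR)-6-ethenyl-2,2,5a,7-tetramethyldecahydro-1-benzoxepin-3-ol | C=C[C@H]1[C@@H](C)CC[C@H]2OC(C)(C)[C@H](O)CC[C@@]21C | intermediate
30 | B-alkyl-9-borabicyclo[3.3.1]nonane from 29, C10′ oxygen as its 9-BBN borinate | C1CC2CCCC(C1)B2CC[C@H]3[C@@H](C)CC[C@H]4OC(C)(C)[C@H](OB5C6CCCC5CCC6)CC[C@@]43C | intermediate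
31 | coupled diene alcohol: target skeleton with C3 OTBS and (R)-C10′ OH | CC1=C(CC[C@H]2[C@@H](C)CC[C@H]3OC(C)(C)[C@H](O)CC[C@@]32C)[C@]2(C)CC[C@@H](O[Si](C)(C)C(C)(C)C)C(C)(C)[C@H]2C=C1 | intermediate
32 | C3 O-TBS ether of the target | CC1=C(CC[C@H]2[C@@H](C)CC[C@H]3OC(C)(C)C(=O)CC[C@@]32C)[C@]2(C)CC[C@@H](O[Si](C)(C)C(C)(C)C)C(C)(C)[C@H]2C=C1 | intermediate
33 | CNP0106412.2 | CC1=C(CC[C@H]2[C@@H](C)CC[C@H]3OC(C)(C)C(=O)CC[C@@]32C)[C@]2(C)CC[C@@H](O)C(C)(C)[C@H]2C=C1 | target

Total step count: 20. Longest linear sequence: 12 steps (steps 9–20).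

**Steps most likely to fail**

Step 5 (key step). The cation-level C4 centre may be captured by the neighbouring hydroxyl group (closure to a spiro-epoxide). The C4 radical may be reduced before the shift, or the shift may be slowed by the crowding around C5. The fallback uses a discrete leaving group on C4 in place of hydrogen-atom transfer. It sets out from 7, where 2-lithio-2-(phenylselanyl)propane (from 2,2-bis(phenylselanyl)propane and n-BuLi, THF, −78 °C) is added to the C3 ketone to give the β-hydroxy selenide F1. AgBF4 in CH2Cl2 then ionises the C4–Se bond under non-reducing conditions and drives the ring enlargement of the β-hydroxy selenide. The fallback comes back to the route at 9, which enters the acid stage of step 5.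

Step 13. The ester-deactivated allylsilane may be too weak a nucleophile. The epoxonium ion would then collapse by hydride shift or by exo opening to smaller oxacycles before ring C closes. The fallback raises the nucleophilicity of the terminator by changing its oxidation level. It sets out from 23, which i-Bu2AlH (CH2Cl2, −78 °C) reduces to the diepoxy allylic alcohol F2. TBSCl and imidazole give the silyl ether F3. The same Me3SiOTf/2,6-di-tert-butyl-4-methylpyridine cascade should then give the bicyclic exocyclic alkene F4. Hydrogenation over PtO2 gives the saturated silyl ether F5, and TBAF brings the sequence back to the route at 27.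

Step 1. Facial selectivity of the copper catalyst may be poor on the flat five-membered enone with an α-branched alkenylalane. The fallback uses a silicon-bearing alkenylaluminium reagent and a carbene–copper catalyst suited to cyclopentenones. It sets out from 1. The reagent is [1-(trimethylsilyl)prop-1-en-1-yl]diisobutylaluminium, made from 1-(trimethylsilyl)propyne and i-Bu2AlH. It is added with Cu(OTf)2 and a chiral N-heterocyclic carbene made from its imidazolinium salt. Trapping with Me3SiOTf gives the silyl enol ether F6. MeLi and allyl iodide, as in step 2, give the allyl ketone F7. m-CPBA epoxidises the electron-rich vinylsilane selectively to the epoxysilane F8. Aqueous H2SO4 in THF turns F8 into the ethyl ketone F9. Ozonolysis and acetalisation of the remaining allyl group, as in step 3, bring the sequence back to the route at 7.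

**Further compounds**

F1 | step 5 | 1-[(1R,2S)-2-(2,2-dimethoxyethyl)-3-hydroxy-1-methyl-3-[2-(phenylselanyl)propan-2-yl]cyclopentyl]propan-1-one | OC1(C(C)(C)[Se]c2ccccc2)[C@@H](CC(OC)OC)[C@](C)(C(=O)CC)CC1
F2 | step 13 | (2Z)-5-{(2R,3R)-3-[2-((2R)-3,3-dimethyloxiran-2-yl)ethyl]-3-methyloxiran-2-yl}-3-[(trimethylsilyl)methyl]pent-2-en-1-ol | OC/C=C(\C[Si](C)(C)C)CC[C@H]1O[C@]1(C)CC[C@H]1OC1(C)C
F3 | step 13 | tert-butyldimethylsilyl ether of F2 | CC(C)(C)[Si](C)(C)OC/C=C(\C[Si](C)(C)C)CC[C@H]1O[C@]1(C)CC[C@H]1OC1(C)C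
F4 | step 13 | (3R,5aR,6S,9aR)-6-{[(tert-butyldimethylsilyl)oxy]methyl}-2,2,5a-trimethyl-7-methylidenedecahydro-1-benzoxepin-3-ol | CC(C)(C)[Si](C)(C)OC[C@H]1C(=C)CC[C@H]2OC(C)(C)[C@H](O)CC[C@@]21C
F5 | step 13 | (3R,5aR,6S,7S,9aR)-6-{[(tert-butyldimethylsilyl)oxy]methyl}-2,2,5a,7-tetramethyldecahydro-1-benzoxepin-3-ol | CC(C)(C)[Si](C)(C)OC[C@H]1[C@@H](C)CC[C@H]2OC(C)(C)[C@H](O)CC[C@@]21C
F6 | step 1 | trimethyl({3-methyl-3-[1-(trimethylsilyl)prop-1-en-1-yl]cyclopent-1-en-1-yl}oxy)silane, C10 configured as in 3 | C[Si](C)(C)OC1=C[C@](C)(/C(=C/C)[Si](C)(C)C)CC1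
F7 | step 1 | 2-allyl-3-methyl-3-[1-(trimethylsilyl)prop-1-en-1-yl]cyclopentan-1-one, C5 and C10 configured as in 5 | O=C1[C@@H](CC=C)[C@](C)(/C(=C/C)[Si](C)(C)C)CC1
F8 | step 1 | 2-allyl-3-methyl-3-[3-methyl-2-(trimethylsilyl)oxiran-2-yl]cyclopentan-1-one, epoxide diastereomers | O=C1[C@@H](CC=C)[C@](C)(C2(OC2C)[Si](C)(C)C)CC1
F9 | step 1 | (2S,3R)-2-allyl-3-methyl-3-propanoylcyclopentan-1-one | O=C1[C@@H](CC=C)[C@](C)(C(=O)CC)CC1
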